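The route is cut at C5''–C6'' in ring C, the dihydropyranone. There O1'' links the stereogenic C2'' to C6'', the enol-ether carbon of a vinylogous ester, so the cut turns C6'' into the carbonyl carbon of an ester between the (R)-side-chain acid and (S)-4-hydroxypentan-2-one; both stereocentres come from purchased chiral building blocks and are joined by esterification. In one operation the key step shifts that acyl group from O1'' to the ketone methyl carbon (intramolecular Claisen), and the acid quench recloses and dehydrates ring C and frees the 5-OH. The precursor is the 5-O-MOM chromone carrying this β-acyloxy methyl ketone ester on C6 of ring A.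

Key step: step 10

Assumption: ring A is the benzene ring and ring B the γ-pyrone of the chromone, ring C is numbered O1'', C2'' (bears CH3), C3'', C4'' (ketone), C5'', C6'', and the side chain is C1' (ArCH2) and C2' (stereogenic CH); the MOM acetal is taken to hydrolyse in the same acid stage in which ring C dehydrates, the order of the two events not mattering.

Step 1
Reactants: 1 2',4',6'-trihydroxyacetophenone
Product: 3 noreugenin (5,7-dihydroxy-2-methyl-4H-chromen-4-one), via 3-acetyl-5,7-diacetoxy-2-methylchromone 2 (not isolated)
Conditions: Ac2O, NaOAc, reflux; then aq. Na2CO3, reflux; HCl to pH 3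
Reagents that add atoms: acetic anhydride, CC(=O)OC(C)=O
Why: Kostanecki–Robinson acylation and cyclodehydration builds the 2-methyl-γ-pyrone (ring B) on the symmetrical phloroglucinol nucleus, where no regiochemical choice exists, and hot carbonate then hydrolyses the two aryl acetates and removes the 3-acetyl group by retro-Claisen cleavage.

Step 2
Reactants: 3 noreugenin
Product: 4 eugenin (5-hydroxy-7-methoxy-2-methyl-4H-chromen-4-one)
Conditions: MeI (1.05 equiv), K2CO3, acetone, reflux
Reagents that add atoms: iodomethane, CI
Why: Williamson O-methylation with one equivalent of MeI takes the free, more acidic 7-OH, because the 5-OH is tied up in a hydrogen bond to the C4 carbonyl.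

Step 3
Reactants: 4 eugenin
Product: 5 5-hydroxy-6-iodo-7-methoxy-2-methyl-4H-chromen-4-one
Conditions: BnMe3N·ICl2 (1.05 equiv), CaCO3, CH2Cl2–MeOH, rt
Reagents that add atoms: benzyltrimethylammonium dichloroiodate, C[N+](C)(C)Cc1ccccc1.Cl[I-]Cl
Why: Electrophilic aromatic iodination under buffered, non-acidic conditions is directed ortho to the free 5-OH, i.e. to C6 and not to C8, as is usual for 5-hydroxy-7-alkoxy chromones and flavones, and a single equivalent of the mild dichloroiodate limits di-iodination.

Step 4
Reactants: 5 5-hydroxy-6-iodo-7-methoxy-2-methyl-4H-chromen-4-one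
Product: 6 6-iodo-7-methoxy-5-(methoxymethoxy)-2-methyl-4H-chromen-4-one
Conditions: NaH, MOMCl, DMF, 0 °C → rt
Reagents that add atoms: chloromethyl methyl ether, COCCl
Why: Williamson alkylation of the sodium phenoxide installs the MOM acetal despite chelation and the flanking iodine, which removes the acidic proton before the organozinc and amide-base steps and gives a group that dilute acid strips at the very end.

Step 5
Reactants: 7 methyl (R)-3-hydroxy-2-methylpropanoate
Product: 8 methyl (S)-3-iodo-2-methylpropanoate
Conditions: I2, PPh3, imidazole, CH2Cl2, 0 °C → rt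
Reagents that add atoms: iodine, II
Why: Appel-type iodination converts the primary alcohol without touching the stereocentre, whose descriptor changes from R to S only because CH2I outranks the ester carbon.

Step 6
Reactants: 6 6-iodo-7-methoxy-5-(methoxymethoxy)-2-methyl-4H-chromen-4-one; 8 methyl (S)-3-iodo-2-methylpropanoate
Product: 10 methyl (2R)-3-[7-methoxy-5-(methoxymethoxy)-2-methyl-4-oxo-4H-chromen-6-yl]-2-methylpropanoate, via organozinc iodide 9 (not isolated)
Conditions: 8, Zn dust (I2-activated), DMF, 0 °C → rt; then 6, Pd2(dba)3 (2.5 mol%), SPhos (10 mol%), 50 °C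
Reagents that add atoms: zinc, [Zn] (its atom is present only in intermediate 9)
Why: Negishi cross-coupling: zinc inserts into the primary C–I bond to give the alkylzinc iodide, which couples at the C6–I bond under zerovalent palladium, the bulky electron-rich SPhos promoting oxidative addition at the doubly ortho-substituted iodide and reductive elimination ahead of β-hydride elimination; the stereocentre is a spectator and now reads R.

Step 7
Reactants: 10 methyl (2R)-3-[7-methoxy-5-(methoxymethoxy)-2-methyl-4-oxo-4H-chromen-6-yl]-2-methylpropanoate
Product: 11 (2R)-3-[7-methoxy-5-(methoxymethoxy)-2-methyl-4-oxo-4H-chromen-6-yl]-2-methylpropanoic acid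
Conditions: Me3SnOH (5 equiv), ClCH2CH2Cl, 80 °C; cold 0.1 M HCl wash
Reagents that add atoms: trimethyltin hydroxide, C[Sn](C)(C)O
Why: Trimethyltin hydroxide hydrolyses the methyl ester under nearly neutral conditions (tin-assisted acyl substitution), which avoids the aqueous hydroxide that could open ring B or epimerise C2'.

Step 8
Reactants: 12 ethyl (S)-3-hydroxybutanoate
Product: 14 (S)-4-hydroxypentan-2-one, via Weinreb amide 13 (not isolated)
Conditions: MeNH(OMe)·HCl, i-PrMgCl, THF, −20 °C; then MeMgBr, −20 → 0 °C; aq. NH4Cl, CH2Cl2 extraction, distillation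
Reagents that add atoms: methylmagnesium bromide, C[Mg]Br; N,O-dimethylhydroxylamine hydrochloride, CNOC.Cl (its atoms are present only in intermediate 13)
Why: Chloromagnesium amide aminolysis of the ester gives the Weinreb amide (as its magnesium alkoxide), and MeMgBr then adds once because the chelated tetrahedral adduct survives until the quench (Weinreb ketone synthesis), the carbinol stereocentre being untouched.

Step 9
Reactants: 11 (2R)-3-[7-methoxy-5-(methoxymethoxy)-2-methyl-4-oxo-4H-chromen-6-yl]-2-methylpropanoic acid; 14 (S)-4-hydroxypentan-2-one (1.5 equiv)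
Product: 15 (2S)-4-oxopentan-2-yl (2R)-3-[7-methoxy-5-(methoxymethoxy)-2-methyl-4-oxo-4H-chromen-6-yl]-2-methylpropanoate
Conditions: DCC, DMAP (0.1 equiv), CH2Cl2, 0 °C → rt
Reagents that add atoms: none
Why: Steglich esterification acylates the secondary hydroxyl without breaking the C2''–O bond, so the S configuration is retained, while catalytic DMAP at low temperature keeps the activated acid from epimerising and the β-acyloxy ketone from eliminating.

Step 10
Reactants: 15 (2S)-4-oxopentan-2-yl (2R)-3-[7-methoxy-5-(methoxymethoxy)-2-methyl-4-oxo-4H-chromen-6-yl]-2-methylpropanoate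
Product: 18 CNP0231471.1 (5-hydroxy-7-methoxy-2-methyl-6-{(2R)-2-[(2S)-2-methyl-4-oxo-3,4-dihydro-2H-pyran-6-yl]propyl}-4H-chromen-4-one), via hydroxy diketone 16 (not isolated), via cyclic hemiketal 17 (not isolated)
Conditions: LiN(SiMe3)2 (2.5 equiv), THF, −78 °C, 15 added slowly to the base, then to −20 °C; 2 M aq. HCl, 0 °C → rt
Reagents that add atoms: none
Why: The silylamide removes a proton from the terminal CH3 of the ketone (C5''), and this enolate carbon adds to the ester carbonyl C6'' in a six-membered, 6-(enolendo)-exo-trig array; the tetrahedral adduct opens by release of the C2'' alkoxide, which deprotonates the new 1,3-diketone, so that 16 sits as its lithium enolate and the transfer is irreversible. The closest known reaction is the Baker–Venkataraman O-to-C acyl shift, here in its aliphatic form on a β-acyloxy methyl ketone. On acidification the C2'' hydroxyl adds back to the C6'' carbonyl (6-exo-trig hemiketalisation to 17), water is lost across C5''–C6'' to give the vinylogous ester of ring C, and the peri MOM acetal hydrolyses in the same medium. No stereocentre is created: C2' and C2'' are carried unchanged from 11 and 14, and the hemiketal carbon of 17 ends as sp2. The selectivity required is enolisation at CH3 and not at C3''H2, whose enolate would expel the carboxylate by E1cB; the hindered base at −78 °C, inverse addition that keeps base in excess so that enolates cannot equilibrate, and the fast intramolecular transfer are what secure it. About 2.5 equivalents of base also cover the acidic chromone 2-methyl group, ketone deprotonation and the transfer outrun enolisation of the α-branched ester at C2', and the acid stage is kept cold and brief so that ring C does not reopen by retro-oxa-Michael reaction.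

Compound list
1 | 2',4',6'-trihydroxyacetophenone | CC(=O)c1c(O)cc(O)cc1O | starting material
2 | 3-acetyl-5,7-diacetoxy-2-methylchromone (3-acetyl-2-methyl-4-oxo-4H-chromene-5,7-diyl diacetate) | CC(=O)Oc1cc(OC(C)=O)c2c(c1)oc(C)c(C(C)=O)c2=O | intermediate (not isolated)
3 | noreugenin, 5,7-dihydroxy-2-methyl-4H-chromen-4-one | Cc1cc(=O)c2c(O)cc(O)cc2o1 | intermediate
4 | eugenin, 5-hydroxy-7-methoxy-2-methyl-4H-chromen-4-one | COc1cc(O)c2c(c1)oc(C)cc2=O | intermediate
5 | 5-hydroxy-6-iodo-7-methoxy-2-methyl-4H-chromen-4-one | COc1cc2oc(C)cc(=O)c2c(O)c1I | intermediate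
6 | 6-iodo-7-methoxy-5-(methoxymethoxy)-2-methyl-4H-chromen-4-one | COc1cc2oc(C)cc(=O)c2c(OCOC)c1I | intermediate
7 | methyl (R)-3-hydroxy-2-methylpropanoate | COC(=O)[C@H](C)CO | starting material
8 | methyl (S)-3-iodo-2-methylpropanoate | COC(=O)[C@H](C)CI | intermediate
9 | [(2S)-3-methoxy-2-methyl-3-oxopropyl]zinc iodide | COC(=O)[C@H](C)C[Zn]I | intermediate (not isolated)
10 | methyl (2R)-3-[7-methoxy-5-(methoxymethoxy)-2-methyl-4-oxo-4H-chromen-6-yl]-2-methylpropanoate | COc1cc2oc(C)cc(=O)c2c(OCOC)c1C[C@@H](C)C(=O)OC | intermediate
11 | (2R)-3-[7-methoxy-5-(methoxymethoxy)-2-methyl-4-oxo-4H-chromen-6-yl]-2-methylpropanoic acid | COc1cc2oc(C)cc(=O)c2c(OCOC)c1C[C@@H](C)C(=O)O | intermediate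
12 | ethyl (S)-3-hydroxybutanoate | CCOC(=O)C[C@H](C)O | starting material
13 | (S)-3-hydroxy-N-methoxy-N-methylbutanamide (present as its chloromagnesium alkoxide) | CON(C)C(=O)C[C@H](C)O | intermediate (not isolated)
14 | (S)-4-hydroxypentan-2-one | CC(=O)C[C@H](C)O | intermediate
15 | (2S)-4-oxopentan-2-yl (2R)-3-[7-methoxy-5-(methoxymethoxy)-2-methyl-4-oxo-4H-chromen-6-yl]-2-methylpropanoate | COc1cc2oc(C)cc(=O)c2c(OCOC)c1C[C@@H](C)C(=O)O[C@@H](C)CC(C)=O | intermediate (precursor of the key step)
16 | 6-[(2R,7S)-7-hydroxy-2-methyl-3,5-dioxooctyl]-7-methoxy-5-(methoxymethoxy)-2-methyl-4H-chromen-4-one (present as its lithium enolate) | COc1cc2oc(C)cc(=O)c2c(OCOC)c1C[C@@H](C)C(=O)CC(=O)C[C@H](C)O | intermediate (not isolated)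
17 | 6-{(2R)-2-[(6S)-2-hydroxy-6-methyl-4-oxooxan-2-yl]propyl}-7-methoxy-5-(methoxymethoxy)-2-methyl-4H-chromen-4-one (hemiketal carbon of undefined configuration) | COc1cc2oc(C)cc(=O)c2c(OCOC)c1C[C@@H](C)C1(O)CC(=O)C[C@H](C)O1 | intermediate (not isolated)
18 | CNP0231471.1, 5-hydroxy-7-methoxy-2-methyl-6-{(2R)-2-[(2S)-2-methyl-4-oxo-3,4-dihydro-2H-pyran-6-yl]propyl}-4H-chromen-4-one | COc1cc2oc(C)cc(=O)c2c(O)c1C[C@@H](C)C1=CC(=O)C[C@H](C)O1 | target

Total step count: 10 steps.
Longest linear sequence: 8 steps (steps 1, 2, 3, 4, 6, 7, 9, 10, from compound 1).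

Steps most likely to fail

Step 10. The enolate may move by proton exchange to C3''H2, or form there directly, after which the carboxylate of 11 is expelled by E1cB and the tether is lost before any C–C bond forms. A slower failure is intermolecular attack by the chromone dienolate. The fallback makes the same C5''–C6'' bond intermolecularly, with the C2'' oxygen carrying a poor leaving group, and uses known chemistry. It sets out from 11 and 14. Alcohol 14 would be silylated (TBSCl, imidazole, DMF) to (S)-4-(tert-butyldimethylsilyloxy)pentan-2-one F1. Acid 11 would be activated with 1,1'-carbonyldiimidazole in THF to the acyl imidazolide F2. The kinetic lithium enolate of F1 (LiN(SiMe3)2, THF, −78 °C, about 2.5 equiv, since the acidic product consumes a second equivalent) would be C-acylated by F2 in a Claisen-type ketone acylation to the silyloxy 1,3-diketone F3. Aqueous HCl in THF would then remove the silyl ether and the MOM acetal and cyclodehydrate, so the fallback comes back to the route at target 18.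

Step 6. Oxidative addition and transmetalation at the C6–I bond, which is flanked by OMOM and OMe, may be slow enough that protonolysis of 9 and β-hydride elimination from the alkylpalladium intermediate (net reduction of the C–I bond) take over. The fallback replaces the zinc reagent by an isolable boron homoenolate and a Suzuki–Miyaura coupling. It sets out from 8 (with 6) and comes back at 10. Light-driven radical borylation of 8 with bis(catecholato)diboron in DMF, which needs no base and so cannot eliminate the β-iodo ester, would give the catechol boronate F4. KHF2 in aqueous MeOH would convert it into potassium [(2R)-3-methoxy-2-methyl-3-oxopropyl]trifluoroborate F5. Coupling of F5 with 6 (Pd(OAc)2, RuPhos, K2CO3, toluene–H2O, 85 °C) would then give 10.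

Step 9. DMAP-promoted β-elimination of the newly formed β-acyloxy ketone, dehydration of 14, and loss of the water-soluble, volatile 14 on drying could all erode the ester. The fallback carries the ketone through the esterification as a terminal alkene. It sets out from 11 and comes back at 15, and makes step 8 unnecessary. Acid 11 would be esterified (DCC, DMAP, CH2Cl2) with commercial (S)-pent-4-en-2-ol to the pentenyl ester F6. Tsuji–Wacker oxidation (PdCl2, CuCl, O2, DMF–H2O, rt) would then convert the terminal alkene into the methyl ketone and give 15.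

Further compounds
F1 | step 10 | (S)-4-(tert-butyldimethylsilyloxy)pentan-2-one | CC(=O)C[C@H](C)O[Si](C)(C)C(C)(C)C
F2 | step 10 | acyl imidazolide, 1-{(2R)-3-[7-methoxy-5-(methoxymethoxy)-2-methyl-4-oxo-4H-chromen-6-yl]-2-methylpropanoyl}-1H-imidazole | COc1cc2oc(C)cc(=O)c2c(OCOC)c1C[C@@H](C)C(=O)n1ccnc1
F3 | step 10 | silyloxy 1,3-diketone, 6-[(2R,7S)-7-(tert-butyldimethylsilyloxy)-2-methyl-3,5-dioxooctyl]-7-methoxy-5-(methoxymethoxy)-2-methyl-4H-chromen-4-one | COc1cc2oc(C)cc(=O)c2c(OCOC)c1C[C@@H](C)C(=O)CC(=O)C[C@H](C)O[Si](C)(C)C(C)(C)C
F4 | step 6 | catechol boronate, methyl (2R)-3-(1,3,2-benzodioxaborol-2-yl)-2-methylpropanoate | COC(=O)[C@H](C)CB1Oc2ccccc2O1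
F5 | step 6 | potassium [(2R)-3-methoxy-2-methyl-3-oxopropyl]trifluoroborate | [K+].COC(=O)[C@H](C)C[B-](F)(F)F
F6 | step 9 | pentenyl ester, (2S)-pent-4-en-2-yl (2R)-3-[7-methoxy-5-(methoxymethoxy)-2-methyl-4-oxo-4H-chromen-6-yl]-2-methylpropanoate | COc1cc2oc(C)cc(=O)c2c(OCOC)c1C[C@@H](C)C(=O)O[C@@H](C)CC=C
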